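**Retrosynthetic overview**
1. Last cut: the bridging lactam N–C(=O) bond. Its formation closes the seven- and the nine-membered ring at once, by transannular acylation inside a twelve-membered cyclic amine; that ring comes from an intramolecular sulfonamide Mitsunobu alkylation (N–C5).
2. Next cut: the C1–C2 bond of the ketone, made by Pd-catalysed acylation of a carbamate-stabilised alkylzinc iodide (west amino-lactone) with the acid chloride of the east lactone acid.
3. East half: lactone by anti boron aldol, ozonolysis, lactol oxidation and methylation; C9/C10 by Ireland–Claisen rearrangement that relays the carbinol centre of (R,E)-hex-3-en-2-ol, made by ketoreductase reduction of the achiral enone.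
4. West half: Sharpless aminohydroxylation of an achiral enoate, Z-olefination/lactonization to a butenolide, cis-selective hydrogenation.
5. Ring order: east γ-lactone and west γ-lactone (separate branches), then the twelve-membered azacycle, then caprolactam and nine-membered ring together in the final step.

Assumption: locants C1–C21 follow Stemona-alkaloid numbering (C1 ketone, C3 N-bearing CH, C5–C8 the four CH2 groups, C9a lactam C=O, C10 ethyl-bearing CH, C11–C13 east lactone, C18–C21 west lactone); compounds 1, 3, 12, 21, 22 and 27 are bought.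

**East half (steps 1–12)**

Step 1
Reactants: 1 (3E)-hex-3-en-2-one
Product: 2 (2R,3E)-hex-3-en-2-ol
Conditions: (R)-selective NADPH-dependent ketoreductase (alcohol dehydrogenase, Lactobacillus type), NADP+ (cat.), MgCl2 (1 mM), iPrOH (10 vol%), phosphate buffer pH 7, 30 °C
Reagents that add atoms: none
Why: Enzymatic asymmetric ketone reduction (ketoreductase class) delivers hydride to one face of the methyl ketone and sets the carbinol centre (R), with isopropanol recycling the cofactor and the conjugated alkene left untouched.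

Step 2
Reactants: 3 6-hydroxyhexanoic acid
Product: 5 6-[(tert-butyldiphenylsilyl)oxy]hexanoic acid, via bis-silylated acid 4 (not isolated)
Conditions: tBuPh2SiCl (2.2 equiv), imidazole, DMF, rt; then K2CO3, MeOH/THF/H2O, rt; citric acid work-up
Reagents that add atoms: tert-butyldiphenylsilyl chloride, CC(C)(C)[Si](Cl)(c1ccccc1)c1ccccc1
Why: Silylation of both OH and CO2H followed by mild-base cleavage of the labile silyl ester leaves the robust primary silyl ether that masks C5 until step 23.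

Step 3
Reactants: 2 (2R,3E)-hex-3-en-2-ol, 5 6-[(tert-butyldiphenylsilyl)oxy]hexanoic acid
Product: 6 (2R,3E)-hex-3-en-2-yl 6-[(tert-butyldiphenylsilyl)oxy]hexanoate
Conditions: DCC, DMAP (10 mol%), CH2Cl2, 0 °C to rt
Reagents that add atoms: none
Why: Steglich esterification joins alcohol and acid without touching the carbinol centre or the alkene geometry.

Step 4
Reactants: 6 (2R,3E)-hex-3-en-2-yl 6-[(tert-butyldiphenylsilyl)oxy]hexanoate
Product: 9 (2S,3S,4E)-2-{4-[(tert-butyldiphenylsilyl)oxy]butyl}-3-ethylhex-4-enoic acid, via silyl ketene acetal 7 (not isolated), via trimethylsilyl ester 8 (not isolated)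
Conditions: LiN(iPr)2 (1.15 equiv), Me3SiCl/Et3N (premixed), THF, −78 °C; then rt to 55 °C, 3 h; 1 M HCl
Reagents that add atoms: none
Why: Ireland–Claisen rearrangement: kinetic deprotonation in THF gives the (E)-silyl ketene acetal, and the chair transition state with the carbinol methyl group equatorial transfers the centre of 2 to C9 and C10 (anti) and gives the (E)-propenyl group.

Step 5
Reactants: 9 (2S,3S,4E)-2-{4-[(tert-butyldiphenylsilyl)oxy]butyl}-3-ethylhex-4-enoic acid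
Product: 10 tert-butyl (2S,3S,4E)-2-{4-[(tert-butyldiphenylsilyl)oxy]butyl}-3-ethylhex-4-enoate
Conditions: tBuOC(=NH)CCl3 (2 equiv), BF3·OEt2 (5 mol%), CH2Cl2/cyclohexane, rt
Reagents that add atoms: tert-butyl 2,2,2-trichloroacetimidate, CC(C)(C)OC(=N)C(Cl)(Cl)Cl
Why: Acid-catalysed imidate tert-butylation protects the hindered acid as an ester that survives the later enolate, hydrogenolysis and fluoride steps and cannot lactonize onto the C11 oxygen.

Step 6
Reactants: 10 tert-butyl (2S,3S,4E)-2-{4-[(tert-butyldiphenylsilyl)oxy]butyl}-3-ethylhex-4-enoate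
Product: 11 tert-butyl (2S)-6-[(tert-butyldiphenylsilyl)oxy]-2-[(2R)-1-oxobutan-2-yl]hexanoate
Conditions: O3, CH2Cl2, −78 °C; PPh3, −78 °C to rt
Reagents that add atoms: ozone, [O-][O+]=O
Why: Ozonolysis with reductive work-up cuts the propenyl group to the C11 aldehyde under neutral conditions that do not epimerize the α-centre.

Step 7
Reactants: 12 pent-4-enoic acid
Product: 13 benzyl pent-4-enoate
Conditions: BnBr, K2CO3, DMF, rt
Reagents that add atoms: benzyl bromide, BrCc1ccccc1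
Why: Carboxylate O-alkylation gives the aldol donor as a benzyl ester that is later removed by hydrogenolysis.

Step 8
Reactants: 11 tert-butyl (2S)-6-[(tert-butyldiphenylsilyl)oxy]-2-[(2R)-1-oxobutan-2-yl]hexanoate, 13 benzyl pent-4-enoate
Product: 15 benzyl (2S,3S,4R,5S)-5-(tert-butoxycarbonyl)-9-[(tert-butyldiphenylsilyl)oxy]-4-ethyl-3-hydroxy-2-(prop-2-en-1-yl)nonanoate, via boron enolate 14 (not isolated)
Conditions: 13 (1.5 equiv), (c-C6H11)2BOTf (1.3 equiv), Et3N (1.5 equiv), CH2Cl2, −78 °C, 2 h; 11, −78 to 0 °C; pH 7 buffer, MeOH, 30% H2O2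
Reagents that add atoms: none
Why: Boron-mediated anti-selective aldol reaction: the (E)-enol borinate reacts through a Zimmerman–Traxler chair to give the 2,3-anti adduct and attacks the α-branched aldehyde in the Felkin–Anh sense (matched for E-enolates), setting C11 (S) and C12 (S).

Step 9
Reactants: 15 benzyl (2S,3S,4R,5S)-5-(tert-butoxycarbonyl)-9-[(tert-butyldiphenylsilyl)oxy]-4-ethyl-3-hydroxy-2-(prop-2-en-1-yl)nonanoate
Product: 16 benzyl (2S,3S)-2-[(3R,4S)-4-(tert-butoxycarbonyl)-8-[(tert-butyldiphenylsilyl)oxy]octan-3-yl]-5-hydroxyoxolane-3-carboxylate (lactol; anomer mixture)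
Conditions: O3, CH2Cl2, −78 °C; PPh3, −78 °C to rt
Reagents that add atoms: ozone, [O-][O+]=O
Why: Ozonolysis of the terminal alkene gives an aldehyde that is trapped at once by the C11 hydroxyl as the five-membered lactol.

Step 10
Reactants: 16 benzyl (2S,3S)-2-[(3R,4S)-4-(tert-butoxycarbonyl)-8-[(tert-butyldiphenylsilyl)oxy]octan-3-yl]-5-hydroxyoxolane-3-carboxylate
Product: 17 benzyl (2S,3S)-2-[(3R,4S)-4-(tert-butoxycarbonyl)-8-[(tert-butyldiphenylsilyl)oxy]octan-3-yl]-5-oxooxolane-3-carboxylate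
Conditions: TEMPO (10 mol%), PhI(OAc)2 (1.3 equiv), CH2Cl2, rt
Reagents that add atoms: none
Why: Oxoammonium (TEMPO) oxidation of the lactol gives the γ-lactone without epimerizing the ester-bearing centre.

Step 11
Reactants: 17 benzyl (2S,3S)-2-[(3R,4S)-4-(tert-butoxycarbonyl)-8-[(tert-butyldiphenylsilyl)oxy]octan-3-yl]-5-oxooxolane-3-carboxylate
Product: 18 (2S,3S)-2-[(3R,4S)-4-(tert-butoxycarbonyl)-8-[(tert-butyldiphenylsilyl)oxy]octan-3-yl]-5-oxooxolane-3-carboxylic acid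
Conditions: H2 (1 atm), 10% Pd/C, EtOAc, rt
Reagents that add atoms: none
Why: Hydrogenolysis frees the C1 acid under neutral conditions while tert-butyl ester, silyl ether and lactone stay intact.

Step 12
Reactants: 18 (2S,3S)-2-[(3R,4S)-4-(tert-butoxycarbonyl)-8-[(tert-butyldiphenylsilyl)oxy]octan-3-yl]-5-oxooxolane-3-carboxylic acid
Product: 20 (2S,3S,4S)-2-[(3R,4S)-4-(tert-butoxycarbonyl)-8-[(tert-butyldiphenylsilyl)oxy]octan-3-yl]-4-methyl-5-oxooxolane-3-carboxylic acid, via disodium enolate carboxylate 19 (not isolated)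
Conditions: NaN(SiMe3)2 (2.2 equiv), THF, −78 °C, 1 h; MeI (3 equiv), −78 to −40 °C; 1 M HCl
Reagents that add atoms: iodomethane, CI
Why: Dianion alkylation: methyl iodide enters the lactone enolate anti to the neighbouring carboxylate and the C11 side chain, giving the 3,4-trans lactone (C13 S), while the carboxylate protects its own α-centre (C12) from enolization.

**West half (steps 13–20)**

Step 13
Reactants: 21 2-(benzyloxy)acetaldehyde, 22 ethyl (triphenylphosphoranylidene)acetate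
Product: 23 ethyl (2E)-4-(benzyloxy)but-2-enoate
Conditions: CH2Cl2, rt
Reagents that add atoms: none
Why: Wittig olefination with a stabilized ylide gives the (E)-enoate.

Step 14
Reactants: 23 ethyl (2E)-4-(benzyloxy)but-2-enoate
Product: 24 ethyl (2R,3S)-4-(benzyloxy)-3-[(tert-butoxycarbonyl)amino]-2-hydroxybutanoate
Conditions: tBuOCONH2 (3.1 equiv), tBuOCl (3.05 equiv), NaOH (3.05 equiv), K2OsO2(OH)4 (4 mol%), (DHQ)2PHAL (5 mol%), nPrOH/H2O 1:1, 0 °C to rt
Reagents that add atoms: tert-butyl carbamate, CC(C)(C)OC(N)=O; water, O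
Why: Sharpless asymmetric aminohydroxylation: the K2OsO2(OH)4/(DHQ)2PHAL catalyst adds N and O syn across the (E)-enoate with nitrogen at the β-carbon, setting C3 and C18.

Step 15
Reactants: 24 ethyl (2R,3S)-4-(benzyloxy)-3-[(tert-butoxycarbonyl)amino]-2-hydroxybutanoate
Product: 25 3-tert-butyl 5-ethyl (4S,5R)-4-[(benzyloxy)methyl]-2,2-dimethyl-1,3-oxazolidine-3,5-dicarboxylate
Conditions: Me2C(OMe)2, PPTS (10 mol%), toluene, 80 °C
Reagents that add atoms: 2,2-dimethoxypropane, COC(C)(C)OC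
Why: Acid-catalysed N,O-acetal formation locks the amino alcohol as the trans-oxazolidine and removes the N–H and O–H protons before the hydride and phosphonate steps.

Step 16
Reactants: 25 3-tert-butyl 5-ethyl (4S,5R)-4-[(benzyloxy)methyl]-2,2-dimethyl-1,3-oxazolidine-3,5-dicarboxylate
Product: 26 tert-butyl (4S,5R)-4-[(benzyloxy)methyl]-5-formyl-2,2-dimethyl-1,3-oxazolidine-3-carboxylate
Conditions: iBu2AlH (1.1 equiv), toluene, −78 °C; MeOH, then aq. potassium sodium tartrate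
Reagents that add atoms: none
Why: Low-temperature iBu2AlH reduction stops at the aldehyde through the stable tetrahedral aluminium alkoxide, and the ring-held α-alkoxy centre does not epimerize.

Step 17
Reactants: 26 tert-butyl (4S,5R)-4-[(benzyloxy)methyl]-5-formyl-2,2-dimethyl-1,3-oxazolidine-3-carboxylate, 27 ethyl 2-[bis(2,2,2-trifluoroethoxy)phosphoryl]propanoate
Product: 28 tert-butyl (4S,5S)-4-[(benzyloxy)methyl]-5-[(1Z)-3-ethoxy-2-methyl-3-oxoprop-1-en-1-yl]-2,2-dimethyl-1,3-oxazolidine-3-carboxylate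
Conditions: KN(SiMe3)2, 18-crown-6, THF, −78 °C
Reagents that add atoms: none
Why: Still–Gennari variant of the Horner–Wadsworth–Emmons olefination gives the (Z)-trisubstituted enoate needed for ring closure.

Step 18
Reactants: 28 tert-butyl (4S,5S)-4-[(benzyloxy)methyl]-5-[(1Z)-3-ethoxy-2-methyl-3-oxoprop-1-en-1-yl]-2,2-dimethyl-1,3-oxazolidine-3-carboxylate
Product: 30 tert-butyl N-[(1S)-2-(benzyloxy)-1-[(2S)-4-methyl-5-oxo-2,5-dihydrofuran-2-yl]ethyl]carbamate, via hydroxy enoate 29 (not isolated)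
Conditions: AcOH/H2O 4:1, 45 °C
Reagents that add atoms: none
Why: Acidic hydrolysis of the N,O-acetal frees the C18 hydroxyl, which lactonizes onto the cis-disposed ester to give the butenolide while the Boc group survives.

Step 19
Reactants: 30 tert-butyl N-[(1S)-2-(benzyloxy)-1-[(2S)-4-methyl-5-oxo-2,5-dihydrofuran-2-yl]ethyl]carbamate
Product: 32 tert-butyl N-[(1S)-2-hydroxy-1-[(2S,4S)-4-methyl-5-oxooxolan-2-yl]ethyl]carbamate, via benzyl ether lactone 31 (not isolated)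
Conditions: H2 (3 atm), 5% Rh/Al2O3, EtOAc, rt; then 20% Pd(OH)2/C, H2 (1 atm), EtOH, rt
Reagents that add atoms: none
Why: Heterogeneous hydrogenation adds hydrogen to the butenolide face opposite the C18 substituent, setting C20 (S, 2,4-cis lactone), and hydrogenolysis then removes the benzyl ether.

Step 20
Reactants: 32 tert-butyl N-[(1S)-2-hydroxy-1-[(2S,4S)-4-methyl-5-oxooxolan-2-yl]ethyl]carbamate
Product: 33 tert-butyl N-[(1R)-2-iodo-1-[(2S,4S)-4-methyl-5-oxooxolan-2-yl]ethyl]carbamate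
Conditions: PPh3, I2, imidazole, CH2Cl2, 0 °C to rt
Reagents that add atoms: iodine, II
Why: Appel-type iodination converts the primary alcohol to the iodide without touching carbamate or lactone (the descriptor changes only because of CIP priorities).

**Union and ring closures (steps 21–27)**

Step 21
Reactants: 20 (2S,3S,4S)-2-[(3R,4S)-4-(tert-butoxycarbonyl)-8-[(tert-butyldiphenylsilyl)oxy]octan-3-yl]-4-methyl-5-oxooxolane-3-carboxylic acid, 33 tert-butyl N-[(1R)-2-iodo-1-[(2S,4S)-4-methyl-5-oxooxolan-2-yl]ethyl]carbamate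
Product: 36 tert-butyl (2S)-6-[(tert-butyldiphenylsilyl)oxy]-2-[(1R)-1-{(2S,3S,4S)-3-[(3S)-3-[(tert-butoxycarbonyl)amino]-3-[(2S,4S)-4-methyl-5-oxooxolan-2-yl]propanoyl]-4-methyl-5-oxooxolan-2-yl}propyl]hexanoate, via acid chloride 34 (not isolated), via alkylzinc iodide 35 (not isolated)
Conditions: 20, 1-chloro-N,N,2-trimethylprop-1-en-1-amine (1.2 equiv), CH2Cl2, 0 °C to rt, concentrate; 33 (1.5 equiv), Zn dust (I2-activated, 3 equiv), DMF, rt, 40 min; combine, PdCl2(PPh3)2 (5 mol%), THF/DMF, rt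
Reagents that add atoms: none
Why: Negishi acylation: zinc inserts into the primary C–I bond to give a carbamate-chelated alkylzinc that tolerates the lactone and couples under Pd catalysis with the acid chloride (made with a neutral chloroenamine) to form the C1–C2 ketone without base, so C12 and C3 keep their configuration.

Step 22
Reactants: 36 tert-butyl (2S)-6-[(tert-butyldiphenylsilyl)oxy]-2-[(1R)-1-{(2S,3S,4S)-3-[(3S)-3-[(tert-butoxycarbonyl)amino]-3-[(2S,4S)-4-methyl-5-oxooxolan-2-yl]propanoyl]-4-methyl-5-oxooxolan-2-yl}propyl]hexanoate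
Product: 38 the N-(2-nitrophenylsulfonyl) analogue of 36 (NHBoc replaced by NHSO2C6H4-2-NO2), via ammonium methanesulfonate 37 (not isolated)
Conditions: MeSO3H (3 equiv), tBuOAc/CH2Cl2 4:1, rt, 2 h; then 0 °C, 2-O2NC6H4SO2Cl (1.3 equiv), iPr2NEt (6 equiv, slow addition)
Reagents that add atoms: 2-nitrobenzenesulfonyl chloride, O=S(=O)(Cl)c1ccccc1[N+](=O)[O-]
Why: Selective N-Boc acidolysis in tert-butyl acetate (which regenerates the tert-butyl ester) gives the ammonium salt, which is sulfonylated as it is liberated so the free primary amine has no time to attack the neighbouring lactone, and the nosyl group acidifies N–H for the Mitsunobu step.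

Step 23
Reactants: 38 N-nosyl amino ketone silyl ether
Product: 39 tert-butyl (2S)-6-hydroxy-2-[(1R)-1-{(2S,3S,4S)-4-methyl-3-[(3S)-3-[(2S,4S)-4-methyl-5-oxooxolan-2-yl]-3-[(2-nitrophenyl)sulfonylamino]propanoyl]-5-oxooxolan-2-yl}propyl]hexanoate
Conditions: HF·pyridine, pyridine/THF, 0 °C to rt
Reagents that add atoms: none
Why: Buffered fluoride desilylation frees the C5 alcohol and leaves lactones, ketone, sulfonamide and tert-butyl ester untouched.

Step 24
Reactants: 39 N-nosyl amino ketone alcohol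
Product: 40 tert-butyl ester of the N-(2-nitrophenylsulfonyl) twelve-membered azacycle (ring atoms N, C5–C8, C9, C10, C11, C12, C1, C2, C3; stereocentres as in 39)
Conditions: PPh3 (3 equiv), DIAD (3 equiv), toluene/THF 4:1, 0.002 M, syringe pump, rt
Reagents that add atoms: none
Why: Intramolecular Fukuyama–Mitsunobu alkylation of the acidic nosyl amide by the primary alcohol under high dilution forms the N–C5 bond and the twelve-membered ring under essentially neutral conditions.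

Step 25
Reactants: 40 N-nosyl twelve-membered azacycle tert-butyl ester
Product: 41 the corresponding C9a carboxylic acid
Conditions: CF3CO2H/CH2Cl2 1:2, 0 °C to rt
Reagents that add atoms: none
Why: Acidolysis removes the tert-butyl ester while sulfonamide, lactones and ketone are acid-stable.

Step 26
Reactants: 41 N-nosyl twelve-membered azacycle acid
Product: 42 the corresponding pentafluorophenyl ester
Conditions: C6F5OH (1.5 equiv), EDC·HCl (1.5 equiv), CH2Cl2, 0 °C to rt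
Reagents that add atoms: pentafluorophenol, Oc1c(F)c(F)c(F)c(F)c1F
Why: Carbodiimide esterification installs the active ester while nitrogen is still masked, so the acyl donor is in place before any amine exists.

Step 27
Reactants: 42 N-nosyl twelve-membered azacycle pentafluorophenyl ester
Product: 44 target CNP0311700.3 (3S,9S,10R,11S,12S,13S,18S,20S), via macrocyclic amine 43 (not isolated)
Conditions: PhSH (3 equiv), K2CO3 (4 equiv), MeCN, 0.002 M, rt
Reagents that add atoms: none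
Why: Fukuyama nosyl cleavage by thiolate (Meisenheimer adduct) liberates the secondary amine, which is acylated at once by the transannular active ester (lactamization), closing the seven- and nine-membered rings in one event before the amine can attack the neighbouring lactone.

**Compound list**
1 | (3E)-hex-3-en-2-one | CC/C=C/C(C)=O | starting material
2 | (2R,3E)-hex-3-en-2-ol | CC/C=C/[C@@H](C)O | intermediate
3 | 6-hydroxyhexanoic acid | OCCCCCC(=O)O | starting material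
4 | tert-butyldiphenylsilyl 6-[(tert-butyldiphenylsilyl)oxy]hexanoate (not isolated) | CC(C)(C)[Si](c1ccccc1)(c1ccccc1)OCCCCCC(=O)O[Si](c1ccccc1)(c1ccccc1)C(C)(C)C | intermediate
5 | 6-[(tert-butyldiphenylsilyl)oxy]hexanoic acid | CC(C)(C)[Si](c1ccccc1)(c1ccccc1)OCCCCCC(=O)O | intermediate
6 | (2R,3E)-hex-3-en-2-yl 6-[(tert-butyldiphenylsilyl)oxy]hexanoate | CC/C=C/[C@@H](C)OC(=O)CCCCCO[Si](c1ccccc1)(c1ccccc1)C(C)(C)C | intermediate
7 | (E)-O-trimethylsilyl ketene acetal of 6, chain CH2 cis to the allylic oxygen (not isolated) | CC/C=C/[C@@H](C)O/C(O[Si](C)(C)C)=C\CCCCO[Si](c1ccccc1)(c1ccccc1)C(C)(C)C | intermediate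
8 | trimethylsilyl (2S,3S,4E)-2-{4-[(tert-butyldiphenylsilyl)oxy]butyl}-3-ethylhex-4-enoate (not isolated) | CC(C)(C)[Si](c1ccccc1)(c1ccccc1)OCCCC[C@@H]([C@@H](CC)/C=C/C)C(=O)O[Si](C)(C)C | intermediate
9 | (2S,3S,4E)-2-{4-[(tert-butyldiphenylsilyl)oxy]butyl}-3-ethylhex-4-enoic acid | CC(C)(C)[Si](c1ccccc1)(c1ccccc1)OCCCC[C@@H]([C@@H](CC)/C=C/C)C(=O)O | intermediate
10 | tert-butyl (2S,3S,4E)-2-{4-[(tert-butyldiphenylsilyl)oxy]butyl}-3-ethylhex-4-enoate | CC(C)(C)[Si](c1ccccc1)(c1ccccc1)OCCCC[C@@H]([C@@H](CC)/C=C/C)C(=O)OC(C)(C)C | intermediate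
11 | tert-butyl (2S)-6-[(tert-butyldiphenylsilyl)oxy]-2-[(2R)-1-oxobutan-2-yl]hexanoate | CC(C)(C)[Si](c1ccccc1)(c1ccccc1)OCCCC[C@@H]([C@@H](CC)C=O)C(=O)OC(C)(C)C | intermediate
12 | pent-4-enoic acid | C=CCCC(=O)O | starting material
13 | benzyl pent-4-enoate | C=CCCC(=O)OCc1ccccc1 | intermediate
14 | dicyclohexylboron (E)-enolate of 13, allyl CH2 cis to OBn (not isolated) | C=CC/C=C(\OCc1ccccc1)OB(C1CCCCC1)C1CCCCC1 | intermediate
15 | benzyl (2S,3S,4R,5S)-5-(tert-butoxycarbonyl)-9-[(tert-butyldiphenylsilyl)oxy]-4-ethyl-3-hydroxy-2-(prop-2-en-1-yl)nonanoate | CC(C)(C)[Si](c1ccccc1)(c1ccccc1)OCCCC[C@@H]([C@@H](CC)[C@H](O)[C@H](CC=C)C(=O)OCc1ccccc1)C(=O)OC(C)(C)C | intermediate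
16 | benzyl (2S,3S)-2-[(3R,4S)-4-(tert-butoxycarbonyl)-8-[(tert-butyldiphenylsilyl)oxy]octan-3-yl]-5-hydroxyoxolane-3-carboxylate (anomer mixture) | CC(C)(C)[Si](c1ccccc1)(c1ccccc1)OCCCC[C@@H]([C@@H](CC)[C@@H]1OC(O)C[C@@H]1C(=O)OCc1ccccc1)C(=O)OC(C)(C)C | intermediate
17 | benzyl (2S,3S)-2-[(3R,4S)-4-(tert-butoxycarbonyl)-8-[(tert-butyldiphenylsilyl)oxy]octan-3-yl]-5-oxooxolane-3-carboxylate | CC(C)(C)[Si](c1ccccc1)(c1ccccc1)OCCCC[C@@H]([C@@H](CC)[C@@H]1OC(=O)C[C@@H]1C(=O)OCc1ccccc1)C(=O)OC(C)(C)C | intermediate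
18 | (2S,3S)-2-[(3R,4S)-4-(tert-butoxycarbonyl)-8-[(tert-butyldiphenylsilyl)oxy]octan-3-yl]-5-oxooxolane-3-carboxylic acid | CC(C)(C)[Si](c1ccccc1)(c1ccccc1)OCCCC[C@@H]([C@@H](CC)[C@@H]1OC(=O)C[C@@H]1C(=O)O)C(=O)OC(C)(C)C | intermediate
19 | disodium carboxylate lactone-enolate of 18 (not isolated) | CC(C)(C)[Si](c1ccccc1)(c1ccccc1)OCCCC[C@@H]([C@@H](CC)[C@@H]1OC([O-])=C[C@@H]1C([O-])=O)C(=O)OC(C)(C)C.[Na+].[Na+] | intermediate
20 | (2S,3S,4S)-2-[(3R,4S)-4-(tert-butoxycarbonyl)-8-[(tert-butyldiphenylsilyl)oxy]octan-3-yl]-4-methyl-5-oxooxolane-3-carboxylic acid | CC(C)(C)[Si](c1ccccc1)(c1ccccc1)OCCCC[C@@H]([C@@H](CC)[C@@H]1OC(=O)[C@@H](C)[C@@H]1C(=O)O)C(=O)OC(C)(C)C | intermediate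
21 | 2-(benzyloxy)acetaldehyde | O=CCOCc1ccccc1 | starting material
22 | ethyl (triphenylphosphoranylidene)acetate | CCOC(=O)C=P(c1ccccc1)(c1ccccc1)c1ccccc1 | starting material
23 | ethyl (2E)-4-(benzyloxy)but-2-enoate | CCOC(=O)/C=C/COCc1ccccc1 | intermediate
24 | ethyl (2R,3S)-4-(benzyloxy)-3-[(tert-butoxycarbonyl)amino]-2-hydroxybutanoate | CCOC(=O)[C@H](O)[C@H](COCc1ccccc1)NC(=O)OC(C)(C)C | intermediate
25 | 3-tert-butyl 5-ethyl (4S,5R)-4-[(benzyloxy)methyl]-2,2-dimethyl-1,3-oxazolidine-3,5-dicarboxylate | CCOC(=O)[C@@H]1OC(C)(C)N(C(=O)OC(C)(C)C)[C@H]1COCc1ccccc1 | intermediate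
26 | tert-butyl (4S,5R)-4-[(benzyloxy)methyl]-5-formyl-2,2-dimethyl-1,3-oxazolidine-3-carboxylate | O=C[C@@H]1OC(C)(C)N(C(=O)OC(C)(C)C)[C@H]1COCc1ccccc1 | intermediate
27 | ethyl 2-[bis(2,2,2-trifluoroethoxy)phosphoryl]propanoate | CCOC(=O)C(C)P(=O)(OCC(F)(F)F)OCC(F)(F)F | starting material
28 | tert-butyl (4S,5S)-4-[(benzyloxy)methyl]-5-[(1Z)-3-ethoxy-2-methyl-3-oxoprop-1-en-1-yl]-2,2-dimethyl-1,3-oxazolidine-3-carboxylate | CCOC(=O)/C(C)=C\[C@@H]1OC(C)(C)N(C(=O)OC(C)(C)C)[C@H]1COCc1ccccc1 | intermediate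
29 | ethyl (2Z,4S,5S)-6-(benzyloxy)-5-[(tert-butoxycarbonyl)amino]-4-hydroxy-2-methylhex-2-enoate (not isolated) | CCOC(=O)/C(C)=C\[C@H](O)[C@H](COCc1ccccc1)NC(=O)OC(C)(C)C | intermediate
30 | tert-butyl N-[(1S)-2-(benzyloxy)-1-[(2S)-4-methyl-5-oxo-2,5-dihydrofuran-2-yl]ethyl]carbamate | C(OCc1ccccc1)[C@@H]([C@@H]1C=C(C)C(=O)O1)NC(=O)OC(C)(C)C | intermediate
31 | tert-butyl N-[(1S)-2-(benzyloxy)-1-[(2S,4S)-4-methyl-5-oxooxolan-2-yl]ethyl]carbamate (not isolated) | C(OCc1ccccc1)[C@@H]([C@@H]1C[C@H](C)C(=O)O1)NC(=O)OC(C)(C)C | intermediate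
32 | tert-butyl N-[(1S)-2-hydroxy-1-[(2S,4S)-4-methyl-5-oxooxolan-2-yl]ethyl]carbamate | OC[C@@H]([C@@H]1C[C@H](C)C(=O)O1)NC(=O)OC(C)(C)C | intermediate
33 | tert-butyl N-[(1R)-2-iodo-1-[(2S,4S)-4-methyl-5-oxooxolan-2-yl]ethyl]carbamate | IC[C@@H]([C@@H]1C[C@H](C)C(=O)O1)NC(=O)OC(C)(C)C | intermediate
34 | acid chloride of 20 (not isolated) | CC(C)(C)[Si](c1ccccc1)(c1ccccc1)OCCCC[C@@H]([C@@H](CC)[C@@H]1OC(=O)[C@@H](C)[C@@H]1C(Cl)=O)C(=O)OC(C)(C)C | intermediate
35 | {(2R)-2-[(tert-butoxycarbonyl)amino]-2-[(2S,4S)-4-methyl-5-oxooxolan-2-yl]ethyl}zinc iodide (not isolated) | I[Zn]C[C@@H]([C@@H]1C[C@H](C)C(=O)O1)NC(=O)OC(C)(C)C | intermediate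
36 | tert-butyl (2S)-6-[(tert-butyldiphenylsilyl)oxy]-2-[(1R)-1-{(2S,3S,4S)-3-[(3S)-3-[(tert-butoxycarbonyl)amino]-3-[(2S,4S)-4-methyl-5-oxooxolan-2-yl]propanoyl]-4-methyl-5-oxooxolan-2-yl}propyl]hexanoate | CC(C)(C)[Si](c1ccccc1)(c1ccccc1)OCCCC[C@@H]([C@@H](CC)[C@@H]1OC(=O)[C@@H](C)[C@@H]1C(=O)C[C@@H]([C@@H]1C[C@H](C)C(=O)O1)NC(=O)OC(C)(C)C)C(=O)OC(C)(C)C | intermediate
37 | ammonium methanesulfonate of de-Boc 36 (not isolated) | CC(C)(C)[Si](c1ccccc1)(c1ccccc1)OCCCC[C@@H]([C@@H](CC)[C@@H]1OC(=O)[C@@H](C)[C@@H]1C(=O)C[C@@H]([C@@H]1C[C@H](C)C(=O)O1)[NH3+])C(=O)OC(C)(C)C.CS(=O)(=O)[O-] | intermediate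
38 | tert-butyl (2S)-6-[(tert-butyldiphenylsilyl)oxy]-2-[(1R)-1-{(2S,3S,4S)-4-methyl-3-[(3S)-3-[(2S,4S)-4-methyl-5-oxooxolan-2-yl]-3-[(2-nitrophenyl)sulfonylamino]propanoyl]-5-oxooxolan-2-yl}propyl]hexanoate | CC(C)(C)[Si](c1ccccc1)(c1ccccc1)OCCCC[C@@H]([C@@H](CC)[C@@H]1OC(=O)[C@@H](C)[C@@H]1C(=O)C[C@@H]([C@@H]1C[C@H](C)C(=O)O1)NS(=O)(=O)c1ccccc1[N+](=O)[O-])C(=O)OC(C)(C)C | intermediate
39 | tert-butyl (2S)-6-hydroxy-2-[(1R)-1-{(2S,3S,4S)-4-methyl-3-[(3S)-3-[(2S,4S)-4-methyl-5-oxooxolan-2-yl]-3-[(2-nitrophenyl)sulfonylamino]propanoyl]-5-oxooxolan-2-yl}propyl]hexanoate | OCCCC[C@@H]([C@@H](CC)[C@@H]1OC(=O)[C@@H](C)[C@@H]1C(=O)C[C@@H]([C@@H]1C[C@H](C)C(=O)O1)NS(=O)(=O)c1ccccc1[N+](=O)[O-])C(=O)OC(C)(C)C | intermediate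
40 | N-(2-nitrophenylsulfonyl) twelve-membered azacycle, tert-butyl ester (N bonded to C5 and C3; stereocentres as in 39) | O=S(=O)(c1ccccc1[N+](=O)[O-])N1CCCC[C@H](C(=O)OC(C)(C)C)[C@@H](CC)[C@@H]2OC(=O)[C@@H](C)[C@@H]2C(=O)C[C@H]1[C@@H]1C[C@H](C)C(=O)O1 | intermediate
41 | N-(2-nitrophenylsulfonyl) twelve-membered azacycle, C9a carboxylic acid | O=S(=O)(c1ccccc1[N+](=O)[O-])N1CCCC[C@H](C(=O)O)[C@@H](CC)[C@@H]2OC(=O)[C@@H](C)[C@@H]2C(=O)C[C@H]1[C@@H]1C[C@H](C)C(=O)O1 | intermediate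
42 | N-(2-nitrophenylsulfonyl) twelve-membered azacycle, pentafluorophenyl ester | O=S(=O)(c1ccccc1[N+](=O)[O-])N1CCCC[C@H](C(=O)Oc2c(F)c(F)c(F)c(F)c2F)[C@@H](CC)[C@@H]2OC(=O)[C@@H](C)[C@@H]2C(=O)C[C@H]1[C@@H]1C[C@H](C)C(=O)O1 | intermediate
43 | twelve-membered secondary amine, pentafluorophenyl ester (not isolated) | N1CCCC[C@H](C(=O)Oc2c(F)c(F)c(F)c(F)c2F)[C@@H](CC)[C@@H]2OC(=O)[C@@H](C)[C@@H]2C(=O)C[C@H]1[C@@H]1C[C@H](C)C(=O)O1 | intermediate
44 | CNP0311700.3, bridged keto-lactam bis-lactone (3S,9S,10R,11S,12S,13S,18S,20S) | CC[C@H]1[C@@H]2OC(=O)[C@@H](C)[C@@H]2C(=O)C[C@@H]([C@@H]2C[C@H](C)C(=O)O2)N2CCCC[C@@H]1C2=O | target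

**Totals**
Total step count: 27. Longest linear sequence: 17 steps (1, 3, 4, 5, 6, 8, 9, 10, 11, 12, 21, 22, 23, 24, 25, 26, 27; from 1 to 44).

**Steps most likely to fail, with fallbacks**

Step 8 (anti aldol, facial selectivity on the α-branched aldehyde). If Felkin control is poor, set out from aldehyde 11 and build the two centres one after the other under catalyst control. Roskamp homologation with benzyl diazoacetate and SnCl2 (10 mol%, CH2Cl2) gives the β-keto ester benzyl (4R,5S)-5-(tert-butoxycarbonyl)-9-[(tert-butyldiphenylsilyl)oxy]-4-ethyl-3-oxononanoate F1. Hydrogenation with RuCl2[(S)-BINAP] (or a ketoreductase of the same facial preference) gives benzyl (3R,4R,5S)-5-(tert-butoxycarbonyl)-9-[(tert-butyldiphenylsilyl)oxy]-4-ethyl-3-hydroxynonanoate F2. LiN(iPr)2 (2.2 equiv, THF, −78 to −20 °C) then forms the dilithium alkoxide enolate of F2 F3, which is allylated by allyl bromide anti to the alkoxide (Fráter–Seebach alkylation); this returns to the route at 15.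

Step 21 (alkylzinc acylation; possible β-elimination of the zinc reagent or sluggish coupling with the hindered acid chloride). Set out from acid 20 and iodide 33 and make the ketone by carbonyl addition and oxidation instead:
- BH3·SMe2 (THF, 0 °C) reduces the acid selectively to tert-butyl (2S)-6-[(tert-butyldiphenylsilyl)oxy]-2-[(1R)-1-[(2S,3R,4S)-3-(hydroxymethyl)-4-methyl-5-oxooxolan-2-yl]propyl]hexanoate F4.
- Dess–Martin periodinane gives tert-butyl (2S)-6-[(tert-butyldiphenylsilyl)oxy]-2-[(1R)-1-[(2S,3S,4S)-3-formyl-4-methyl-5-oxooxolan-2-yl]propyl]hexanoate F5.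
- Iodide 33 with CrCl2 (4 equiv) and catalytic cyanocobalamin (C63H88CoN14O14P) in DMF gives {(2R)-2-[(tert-butoxycarbonyl)amino]-2-[(2S,4S)-4-methyl-5-oxooxolan-2-yl]ethyl}chromium dichloride F6, which adds to F5 (Takai-type Nozaki–Hiyama alkylation) to give the C1 carbinol of 36 (epimer mixture at C1) F7.
- Dess–Martin oxidation of F7 returns to the route at 36.

Step 24 (Mitsunobu macrocyclization; oligomers or hydrazide by-products). Set out from alcohol 39 and replace the redox condensation by a classical intramolecular SN2 alkylation. PPh3/I2/imidazole gives tert-butyl (2S)-6-iodo-2-[(1R)-1-{(2S,3S,4S)-4-methyl-3-[(3S)-3-[(2S,4S)-4-methyl-5-oxooxolan-2-yl]-3-[(2-nitrophenyl)sulfonylamino]propanoyl]-5-oxooxolan-2-yl}propyl]hexanoate F8. Slow addition of F8 to Cs2CO3 in MeCN (0.002 M, 40 °C) closes the ring through the caesium sulfonamide (Fukuyama alkylation); this returns to the route at 40.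

**Further compounds**
F1 | step 8 | benzyl (4R,5S)-5-(tert-butoxycarbonyl)-9-[(tert-butyldiphenylsilyl)oxy]-4-ethyl-3-oxononanoate | CC(C)(C)[Si](c1ccccc1)(c1ccccc1)OCCCC[C@@H]([C@@H](CC)C(=O)CC(=O)OCc1ccccc1)C(=O)OC(C)(C)C
F2 | step 8 | benzyl (3R,4R,5S)-5-(tert-butoxycarbonyl)-9-[(tert-butyldiphenylsilyl)oxy]-4-ethyl-3-hydroxynonanoate | CC(C)(C)[Si](c1ccccc1)(c1ccccc1)OCCCC[C@@H]([C@@H](CC)[C@H](O)CC(=O)OCc1ccccc1)C(=O)OC(C)(C)C
F3 | step 8 | dilithium alkoxide enolate of F2 | CC(C)(C)[Si](c1ccccc1)(c1ccccc1)OCCCC[C@@H]([C@@H](CC)[C@H]([O-])C=C([O-])OCc1ccccc1)C(=O)OC(C)(C)C.[Li+].[Li+]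
F4 | step 21 | tert-butyl (2S)-6-[(tert-butyldiphenylsilyl)oxy]-2-[(1R)-1-[(2S,3R,4S)-3-(hydroxymethyl)-4-methyl-5-oxooxolan-2-yl]propyl]hexanoate | CC(C)(C)[Si](c1ccccc1)(c1ccccc1)OCCCC[C@@H]([C@@H](CC)[C@@H]1OC(=O)[C@@H](C)[C@@H]1CO)C(=O)OC(C)(C)C
F5 | step 21 | tert-butyl (2S)-6-[(tert-butyldiphenylsilyl)oxy]-2-[(1R)-1-[(2S,3S,4S)-3-formyl-4-methyl-5-oxooxolan-2-yl]propyl]hexanoate | CC(C)(C)[Si](c1ccccc1)(c1ccccc1)OCCCC[C@@H]([C@@H](CC)[C@@H]1OC(=O)[C@@H](C)[C@@H]1C=O)C(=O)OC(C)(C)C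
F6 | step 21 | {(2R)-2-[(tert-butoxycarbonyl)amino]-2-[(2S,4S)-4-methyl-5-oxooxolan-2-yl]ethyl}chromium dichloride | Cl[Cr](Cl)C[C@@H]([C@@H]1C[C@H](C)C(=O)O1)NC(=O)OC(C)(C)C
F7 | step 21 | C1 carbinol of 36 (epimer mixture at C1) | CC(C)(C)[Si](c1ccccc1)(c1ccccc1)OCCCC[C@@H]([C@@H](CC)[C@@H]1OC(=O)[C@@H](C)[C@@H]1C(O)C[C@@H]([C@@H]1C[C@H](C)C(=O)O1)NC(=O)OC(C)(C)C)C(=O)OC(C)(C)C
F8 | step 24 | tert-butyl (2S)-6-iodo-2-[(1R)-1-{(2S,3S,4S)-4-methyl-3-[(3S)-3-[(2S,4S)-4-methyl-5-oxooxolan-2-yl]-3-[(2-nitrophenyl)sulfonylamino]propanoyl]-5-oxooxolan-2-yl}propyl]hexanoate | ICCCC[C@@H]([C@@H](CC)[C@@H]1OC(=O)[C@@H](C)[C@@H]1C(=O)C[C@@H]([C@@H]1C[C@H](C)C(=O)O1)NS(=O)(=O)c1ccccc1[N+](=O)[O-])C(=O)OC(C)(C)C
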